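**Retrosynthetic overview**

1. The central ring of target 10 is a resorcinol: C1 and C3 carry OH, C2 is the CH between them, C4 and C6 carry 4-hydroxybenzyl groups and C5 the 2-phenylethyl group. The strategy reads this ring as the aromatised form of cyclohexane-1,3-dione 8, in which C2–C3(=O)–C4 is a methyl ketone unit and C5–C6–C1 is a β-phenethyl, α-benzyl acrylate unit.
2. Disconnections, backwards: four O–CH3 bonds (BBr3); arene to dione 8 (I2/MeOH); C4–C5 (Michael) and C1–C2 (Claisen) of 8 to ketone 6 and enoate 5; C5=C6 of 5 to phosphonate 3 and aldehyde 4 (HWE); 3 to 1 and 2 (alkylation).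
3. Ring order: the three outer benzene rings are bought; the central six-membered ring is the only ring built, closed in step 3 and aromatised in step 4.

Key step: step 3

Remark: the target has no stereocentre, axis or plane of chirality, so it is a single achiral compound and no enantiocontrol is needed; the sp3 centres of 3, 7 and 8 are transient.

**Route**

Step 1
Reactants: 1 trimethyl phosphonoacetate (used in slight excess); 2 4-methoxybenzyl chloride
Product: 3 methyl 2-(dimethoxyphosphoryl)-3-(4-methoxyphenyl)propanoate (racemic)
Conditions: NaH, THF/DMF, 0 °C; then 2, NaI (cat.), rt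
Reagents that add atoms: none
Why: SN2 C-alkylation of the stabilised phosphonoacetate carbanion by a reactive benzylic chloride, with excess 1 limiting double alkylation; the new CH centre is racemic and becomes sp2 in step 2.

Step 2
Reactants: 3 methyl 2-(dimethoxyphosphoryl)-3-(4-methoxyphenyl)propanoate; 4 3-phenylpropanal
Product: 5 methyl (E)-2-(4-methoxybenzyl)-5-phenylpent-2-enoate
Conditions: NaH, THF, 0 °C; then 4, 0 °C → rt
Reagents that add atoms: none
Why: Horner–Wadsworth–Emmons olefination of an α-substituted phosphonoacetate with an unhindered aliphatic aldehyde should give the trisubstituted enoate, mainly E; any Z isomer can be carried on because step 3 destroys the alkene geometry.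

Step 3
Reactants: 5 methyl (E)-2-(4-methoxybenzyl)-5-phenylpent-2-enoate; 6 4-(4-methoxyphenyl)butan-2-one
Product: 8 4,6-bis(4-methoxybenzyl)-5-(2-phenylethyl)cyclohexane-1,3-dione (mixture of diastereomers), via keto ester Michael adduct 7 (not isolated)
Conditions: t-BuOK (2.2 equiv), THF, 0 °C (6, then 5) → 60 °C; then 1 M HCl
Reagents that add atoms: none
Why: t-BuOK deprotonates 6 reversibly, and proton exchange lets the more substituted potassium enolate accumulate; its carbon (C3 of the butanone, already carrying the 4-methoxybenzyl group) adds to the β-carbon of 5 and forms C4–C5 of keto ester 7. Proton transfer then gives the methyl-side enolate of 7, whose carbon (future C2) attacks the ester carbonyl (future C1) and expels methoxide in a 6-(enolendo)-exo-trig Claisen closure, the only ring formed in the step. The 1,3-dione is deprotonated at C2 at once to its stabilised potassium enolate, which takes it out of all equilibria and pulls the slow, reversible conjugate addition forward. The closest known reaction type is the consecutive Michael–Claisen [3+3] annulation of methyl ketones with α,β-unsaturated esters under t-BuOK, here applied to a more hindered α,β-disubstituted enoate. C4, C5 and C6 become sp3 centres without control, which is acceptable because all three become aromatic sp2 carbons in step 4. The selectivity needed is regiochemical, conjugate addition from the internal α-carbon and acylation from the methyl carbon: enolate equilibration secures the first, and ring size secures the second, since closure from the internal carbon of 7 would need a four-membered ring.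

Step 4
Reactants: 8 4,6-bis(4-methoxybenzyl)-5-(2-phenylethyl)cyclohexane-1,3-dione
Product: 9 1,5-dimethoxy-2,4-bis(4-methoxybenzyl)-3-(2-phenylethyl)benzene
Conditions: I2 (2 equiv), MeOH, reflux; aq Na2S2O3 work-up
Reagents that add atoms: methanol, CO
Why: Iodine–methanol oxidative aromatisation of a cyclohexane-1,3-dione: HI formed in situ catalyses enol ether formation, iodination at the α-carbon C4 or C6 and loss of HI supply the missing unsaturation, and the ring should emerge as the resorcinol dimethyl ether, while iodination at C2 is reversed by HI and the anisole rings and benzylic CH2 groups are inert to I2 alone.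

Step 5
Reactants: 9 1,5-dimethoxy-2,4-bis(4-methoxybenzyl)-3-(2-phenylethyl)benzene
Product: 10 4,6-bis(4-hydroxybenzyl)-5-(2-phenylethyl)benzene-1,3-diol (target)
Conditions: BBr3 (6 equiv), CH2Cl2, −78 °C → rt; then MeOH, H2O
Reagents that add atoms: none
Why: BBr3 ether cleavage (complexation at oxygen, bromide attack at methyl) should remove all four aryl methyl ethers; there is no other Lewis-basic or acid-labile group, and the diarylmethane and bibenzyl C–C bonds should stay intact at or below room temperature.

**Compound list**

1 | trimethyl phosphonoacetate | COC(=O)CP(=O)(OC)OC | starting material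
2 | 4-methoxybenzyl chloride | COc1ccc(CCl)cc1 | starting material
3 | methyl 2-(dimethoxyphosphoryl)-3-(4-methoxyphenyl)propanoate (racemic) | COC(=O)C(Cc1ccc(OC)cc1)P(=O)(OC)OC | intermediate
4 | 3-phenylpropanal | O=CCCc1ccccc1 | starting material
5 | methyl (E)-2-(4-methoxybenzyl)-5-phenylpent-2-enoate | COC(=O)/C(Cc1ccc(OC)cc1)=C/CCc1ccccc1 | intermediate
6 | 4-(4-methoxyphenyl)butan-2-one | COc1ccc(CCC(C)=O)cc1 | starting material
7 | methyl 2,4-bis(4-methoxybenzyl)-5-oxo-3-(2-phenylethyl)hexanoate (diastereomer mixture, formed as its potassium enolate, not isolated) | COC(=O)C(Cc1ccc(OC)cc1)C(CCc1ccccc1)C(Cc1ccc(OC)cc1)C(C)=O | intermediate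
8 | 4,6-bis(4-methoxybenzyl)-5-(2-phenylethyl)cyclohexane-1,3-dione (diastereomer mixture, keto/enol tautomers) | O=C1CC(=O)C(Cc2ccc(OC)cc2)C(CCc2ccccc2)C1Cc1ccc(OC)cc1 | intermediate
9 | 1,5-dimethoxy-2,4-bis(4-methoxybenzyl)-3-(2-phenylethyl)benzene | COc1cc(OC)c(Cc2ccc(OC)cc2)c(CCc2ccccc2)c1Cc1ccc(OC)cc1 | intermediate
10 | 4,6-bis(4-hydroxybenzyl)-5-(2-phenylethyl)benzene-1,3-diol (achiral) | Oc1ccc(Cc2c(O)cc(O)c(Cc3ccc(O)cc3)c2CCc2ccccc2)cc1 | target

**Step count**

Total steps: 5. Longest linear sequence: 5 (1/2 → 3 → 5 → 8 → 9 → 10).

**Steps most likely to fail**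

Step 3. Conjugate addition of the hindered secondary enolate carbon to the α,β-disubstituted enoate may be too slow. Then γ-deprotonation of 5 (deconjugation, dienolate self-addition) or aldol self-condensation of 6 may take over. Addition through the methyl-side enolate is also possible and, after closure from the internal carbon, would lead to the 2,4-dibenzyl regioisomer. The fallback installs the C6 benzyl group after ring formation, so that the annulation runs on a β-monosubstituted enoate, the usual case for this reaction. It sets out from 1 and 4: Horner–Wadsworth–Emmons olefination (NaH, THF) should give methyl (E)-5-phenylpent-2-enoate F1. Annulation of F1 with 6 (t-BuOK, THF, 0 °C → rt) should pass through methyl 4-(4-methoxybenzyl)-5-oxo-3-(2-phenylethyl)hexanoate F2 to 4-(4-methoxybenzyl)-5-(2-phenylethyl)cyclohexane-1,3-dione F3. The dianion of F3 (LDA 2.2 equiv, THF–HMPA, −78 → 0 °C) should be alkylated with 2 at the less hindered γ-methylene C6, and the fallback comes back to the route at 8.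

Step 4. Iodination at C2 or stalling at the enol ether stage, because the α-carbons C4 and C6 are tertiary and crowded, may prevent clean dehydrogenation. Partial O-methylation would give a mixture of ether stages; these should converge in step 5, but they complicate purification. The fallback separates enol ether formation, α′-functionalisation and elimination, setting out from 8. O-Methylation (HC(OMe)3, TsOH cat., MeOH) should give 3-methoxy-4,6-bis(4-methoxybenzyl)-5-(2-phenylethyl)cyclohex-2-en-1-one F4; only one constitution is possible because the two carbonyls of 8 are constitutionally equivalent. Kinetic α′-deprotonation and selenenylation (LDA, THF, −78 °C; PhSeCl) should give 3-methoxy-4,6-bis(4-methoxybenzyl)-5-(2-phenylethyl)-6-(phenylselanyl)cyclohex-2-en-1-one F5. Oxidation (H2O2, pyridine, CH2Cl2, 0 °C → rt), with syn-elimination into the ring and enolisation, should give 5-methoxy-2,4-bis(4-methoxybenzyl)-3-(2-phenylethyl)phenol F6. BBr3 as in step 5 then cleaves its three methyl ethers, and the fallback comes back to the route at 10.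

Step 2. Olefination by the hindered α-benzyl phosphonate anion may be slow enough for base-induced enolisation and self-aldol condensation of aldehyde 4 to consume the aldehyde. The fallback builds the alkene by aldol addition and dehydration, setting out from 4 and bypassing 3. The lithium enolate of purchased methyl 3-(4-methoxyphenyl)propanoate F7 (LDA, THF, −78 °C) should add to 4 to give methyl 3-hydroxy-2-(4-methoxybenzyl)-5-phenylpentanoate F8 as a diastereomer mixture. Mesylation (MsCl, Et3N, CH2Cl2, 0 °C) should give methyl 2-(4-methoxybenzyl)-3-(methylsulfonyloxy)-5-phenylpentanoate F9. E1cB elimination (DBU, toluene, 80 °C) comes back to the route at 5; either alkene geometry is usable.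

**Further compounds**

F1 | step 3 | methyl (E)-5-phenylpent-2-enoate | COC(=O)/C=C/CCc1ccccc1
F2 | step 3 | methyl 4-(4-methoxybenzyl)-5-oxo-3-(2-phenylethyl)hexanoate (not isolated) | COC(=O)CC(CCc1ccccc1)C(Cc1ccc(OC)cc1)C(C)=O
F3 | step 3 | 4-(4-methoxybenzyl)-5-(2-phenylethyl)cyclohexane-1,3-dione | O=C1CC(=O)C(Cc2ccc(OC)cc2)C(CCc2ccccc2)C1
F4 | step 4 | 3-methoxy-4,6-bis(4-methoxybenzyl)-5-(2-phenylethyl)cyclohex-2-en-1-one | COC1=CC(=O)C(Cc2ccc(OC)cc2)C(CCc2ccccc2)C1Cc1ccc(OC)cc1
F5 | step 4 | 3-methoxy-4,6-bis(4-methoxybenzyl)-5-(2-phenylethyl)-6-(phenylselanyl)cyclohex-2-en-1-one | COC1=CC(=O)C(Cc2ccc(OC)cc2)([Se]c2ccccc2)C(CCc2ccccc2)C1Cc1ccc(OC)cc1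
F6 | step 4 | 5-methoxy-2,4-bis(4-methoxybenzyl)-3-(2-phenylethyl)phenol | COc1cc(O)c(Cc2ccc(OC)cc2)c(CCc2ccccc2)c1Cc1ccc(OC)cc1
F7 | step 2 | methyl 3-(4-methoxyphenyl)propanoate (purchased, not made) | COC(=O)CCc1ccc(OC)cc1
F8 | step 2 | methyl 3-hydroxy-2-(4-methoxybenzyl)-5-phenylpentanoate (diastereomer mixture) | COC(=O)C(Cc1ccc(OC)cc1)C(O)CCc1ccccc1
F9 | step 2 | methyl 2-(4-methoxybenzyl)-3-(methylsulfonyloxy)-5-phenylpentanoate | COC(=O)C(Cc1ccc(OC)cc1)C(OS(C)(=O)=O)CCc1ccccc1
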